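**Retrosynthetic overview**
1. The ester C–O bond is cut last: acylation of the 3β-hydroxyl of the triol enone with (R)-2-methylbutanoic acid.
2. The C11 hydroxyl and the 6,7-alkene come from a singlet-oxygen ene reaction on a 7(11)-isopropylidene 8-ketone; the C3 carbinol comes from hydroxyl-directed reduction of a 3-keto-4-ol.
3. Key C3–C4 bond: the C3 aldehyde carbon, as its carbene-bound acyl anion, attacks the C4 methyl-ketone carbonyl carbon (intramolecular crossed benzoin), closing ring A and setting C4.
4. The keto-aldehyde comes from one double oxidative cleavage of a butenyl/isopropenyl cyclohexanone; the isopropylidene comes from aldol condensation with acetone.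
5. Ring B is the six-membered ring of (+)-verbenone, released by cyclobutane fragmentation after copper-catalysed butenyl addition (sets C10; C5 is the pinane bridgehead). Ring order: B from the chiral pool, then A.

Assumption: (1R,5R)-(+)-verbenone and (R)-2-methylbutanoic acid are bought enantiopure; eudesmane numbering is used (ring A = C1–C5 and C10, ring B = C5–C10, C11 on C7); catalyst-bound species and the boron-bound alkoxide of step 6 are not numbered.

Step 1
Reactants: 1 (1R,5R)-(+)-verbenone; 2 but-3-en-1-ylmagnesium bromide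
Product: 4 (1R,4R,5R)-4-(but-3-en-1-yl)-4,6,6-trimethylbicyclo[3.1.1]heptan-2-one, via bromomagnesium enolate 3 (not isolated)
Conditions: 2 (1.5 equiv), CuBr·SMe2 (10 mol %), THF, −40 → 0 °C; then 1 M HCl
Reagents that add atoms: but-3-en-1-ylmagnesium bromide (2), C=CCC[Mg]Br
Why: Copper-catalysed conjugate addition of a Grignard reagent to the β,β-disubstituted enone, in which the copper-bound butenyl group can reach C4 only from the face opposite the gem-dimethyl bridge, so the future C10 quaternary centre is set by the existing bridgeheads.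

Step 2
Reactants: 4 (1R,4R,5R)-4-(but-3-en-1-yl)-4,6,6-trimethylbicyclo[3.1.1]heptan-2-one
Product: 7 (3R,4S)-3-(but-3-en-1-yl)-3-methyl-4-(prop-1-en-2-yl)cyclohexan-1-one, via iodo silyl enol ether 5 (not isolated), via isopropenyl silyl enol ether 6 (not isolated)
Conditions: TMSCl, NaI, MeCN, 0 °C; then DBU, 0 °C → rt; then 1 M HCl, THF
Reagents that add atoms: none
Why: Iodotrimethylsilane silylates the carbonyl and triggers heterolysis of the strained cyclobutane bond between the α-bridgehead and the gem-dimethyl carbon (Lewis-acid-promoted retro-aldol-type fragmentation of a pinane ketone), and E2 elimination of the resulting tertiary iodide goes to the isopropenyl alkene because the ring methine next to the quaternary carbon is shielded; no bond to C5 or C10 is broken, so both centres are kept.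

Step 3
Reactants: 7 (3R,4S)-3-(but-3-en-1-yl)-3-methyl-4-(prop-1-en-2-yl)cyclohexan-1-one; 8 acetone
Product: 12 (4S,5R)-5-(but-3-en-1-yl)-5-methyl-4-(prop-1-en-2-yl)-2-(propan-2-ylidene)cyclohexan-1-one, via lithium enolate 9 (not isolated), via lithium aldolate 10 (not isolated), via mesylate 11 (not isolated)
Conditions: LiN(iPr)2, THF, −78 °C; acetone; MsCl, −78 → 0 °C; DBU, 0 °C → rt
Reagents that add atoms: acetone (8), CC(C)=O
Why: Aldol condensation in one flask: kinetic deprotonation at the CH2 remote from the quaternary carbon, aldol addition to acetone and E1cB loss of mesylate give the conjugated isopropylidene ketone; the transient C7 centre is destroyed and C5 and C10 are untouched.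

Step 4
Reactants: 12 (4S,5R)-5-(but-3-en-1-yl)-5-methyl-4-(prop-1-en-2-yl)-2-(propan-2-ylidene)cyclohexan-1-one
Product: 14 3-[(1R,2R)-2-acetyl-1-methyl-5-oxo-4-(propan-2-ylidene)cyclohexyl]propanal, via tetraol 13 (not isolated)
Conditions: OsO4 (2 mol %), NMO, acetone–H2O, 0 °C → rt; then NaIO4, rt
Reagents that add atoms: osmium tetroxide, O=[Os](=O)(=O)=O; 4-methylmorpholine N-oxide, C[N+]1([O-])CCOCC1; water, O
Why: Upjohn dihydroxylation followed by periodate (Malaprade) cleavage turns the vinyl group into the C3 aldehyde and the isopropenyl group into the C4 methyl ketone in one flask, while the tetrasubstituted, electron-poor enone alkene does not react with OsO4 and the near-neutral medium leaves the epimerisable C5 centre intact.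

Step 5
Reactants: 14 3-[(1R,2R)-2-acetyl-1-methyl-5-oxo-4-(propan-2-ylidene)cyclohexyl]propanal
Product: 15 (4S,5R,10R)-4-hydroxyeudesm-7(11)-ene-3,8-dione
Conditions: aminoindanol-derived N-C6F5 triazolium tetrafluoroborate (10 mol %, matched antipode, found by testing both), iPr2NEt (10 mol %), toluene, 23 °C
Reagents that add atoms: none
Why: Carbene-catalysed intramolecular crossed aldehyde–ketone benzoin, in which the C3 aldehyde becomes an acyl-anion equivalent (Breslow intermediate) and adds to the C4 ketone through a chair, trans-decalin-like transition state where the enaminol O–H hydrogen-bonds to the ketone oxygen and the bulky azolium sits equatorial, so the new hydroxyl is expected to become equatorial (4α, 4S) with the methyl axial under kinetic control, reinforced by the matched catalyst antipode; the hindered, conjugated C8 ketone is not attacked.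

Step 6
Reactants: 15 (4S,5R,10R)-4-hydroxyeudesm-7(11)-ene-3,8-dione
Product: 16 (3S,4S,5R,10R)-3,4-dihydroxyeudesm-7(11)-en-8-one
Conditions: Me4NBH(OAc)3, MeCN–AcOH (1:1), −20 °C → rt
Reagents that add atoms: none
Why: Hydroxyl-directed triacetoxyborohydride reduction (Saksena–Evans reduction), in which the reagent binds the C4 hydroxyl and delivers hydride to the α face of C3, anti to the axial 4β-methyl, giving the equatorial 3β (3S) alcohol of the trans-diol and leaving the C8 enone, which has no directing hydroxyl, untouched.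

Step 7
Reactants: 16 (3S,4S,5R,10R)-3,4-dihydroxyeudesm-7(11)-en-8-one
Product: 18 (3S,4S,5R,10R)-3,4,11-trihydroxyeudesm-6-en-8-one, via hydroperoxide 17 (not isolated)
Conditions: O2, visible light, tetraphenylporphyrin (1 mol %), CH2Cl2, 0 °C; then PPh3
Reagents that add atoms: oxygen, O=O
Why: Schenck ene reaction of singlet oxygen with the s-cis-locked α-isopropylidene ketone, where the gem effect of enones directs hydrogen abstraction to C6 (the alkyl group geminal to the carbonyl on C7), so oxygen bonds to C11 and the alkene moves to C6=C7, after which PPh3 reduces the hydroperoxide to the tertiary alcohol; no stereocentre is formed.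

Step 8
Reactants: 18 (3S,4S,5R,10R)-3,4,11-trihydroxyeudesm-6-en-8-one; 19 (R)-2-methylbutanoic acid
Product: 20 (3S,4S,5R,10R)-4,11-dihydroxy-8-oxoeudesm-6-en-3-yl (2R)-2-methylbutanoate
Conditions: 19, DCC, DMAP (10 mol %), CH2Cl2, 0 °C → rt
Reagents that add atoms: (R)-2-methylbutanoic acid (19), CC[C@@H](C)C(=O)O
Why: Steglich esterification acylates only the secondary equatorial 3β-hydroxyl, the two tertiary hydroxyls being inert, and low DMAP loading at 0 °C keeps the α-stereocentre of the acid from racemising.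

**Compound list**
1 | (1R,5R)-(+)-verbenone, (1R,5R)-4,6,6-trimethylbicyclo[3.1.1]hept-3-en-2-one | CC1=CC(=O)[C@@H]2C[C@H]1C2(C)C | starting material
2 | but-3-en-1-ylmagnesium bromide | C=CCC[Mg]Br | starting material
3 | bromomagnesium C2=C3 enolate of 4 (same configuration as 4) | C=CCC[C@]1(C)C=C(O[Mg]Br)[C@@H]2C[C@H]1C2(C)C | intermediate
4 | (1R,4R,5R)-4-(but-3-en-1-yl)-4,6,6-trimethylbicyclo[3.1.1]heptan-2-one (butenyl anti to the gem-dimethyl bridge) | C=CCC[C@]1(C)CC(=O)[C@@H]2C[C@H]1C2(C)C | intermediate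
5 | {[(4R,5R)-5-(but-3-en-1-yl)-4-(2-iodopropan-2-yl)-5-methylcyclohex-1-en-1-yl]oxy}trimethylsilane | C=CCC[C@]1(C)CC(O[Si](C)(C)C)=CC[C@H]1C(C)(C)I | intermediate
6 | {[(4S,5R)-5-(but-3-en-1-yl)-5-methyl-4-(prop-1-en-2-yl)cyclohex-1-en-1-yl]oxy}trimethylsilane | C=CCC[C@]1(C)CC(O[Si](C)(C)C)=CC[C@H]1C(C)=C | intermediate
7 | (3R,4S)-3-(but-3-en-1-yl)-3-methyl-4-(prop-1-en-2-yl)cyclohexan-1-one (butenyl and isopropenyl trans) | C=CCC[C@]1(C)CC(=O)CC[C@H]1C(C)=C | intermediate
8 | acetone | CC(C)=O | starting material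
9 | lithium enolate of 7 (C1=C6 enolate, away from the quaternary carbon) | C=CCC[C@]1(C)CC(O[Li])=CC[C@H]1C(C)=C | intermediate
10 | lithium alkoxide of the acetone aldol adduct of 7 (2-(2-oxidopropan-2-yl) ketone, epimers at the new ring carbon) | C=CCC[C@]1(C)CC(=O)C(C(C)(C)O[Li])C[C@H]1C(C)=C | intermediate
11 | methanesulfonate of the aldol adduct (epimers at the same carbon) | C=CCC[C@]1(C)CC(=O)C(C(C)(C)OS(C)(=O)=O)C[C@H]1C(C)=C | intermediate
12 | (4S,5R)-5-(but-3-en-1-yl)-5-methyl-4-(prop-1-en-2-yl)-2-(propan-2-ylidene)cyclohexan-1-one | C=CCC[C@]1(C)CC(=O)C(=C(C)C)C[C@H]1C(C)=C | intermediate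
13 | tetraol from dihydroxylation of both terminal alkenes of 12 (ring centres as in 12, mixture at the two new carbinol carbons) | OCC(O)CC[C@]1(C)CC(=O)C(=C(C)C)C[C@H]1C(C)(O)CO | intermediate
14 | 3-[(1R,2R)-2-acetyl-1-methyl-5-oxo-4-(propan-2-ylidene)cyclohexyl]propanal | O=CCC[C@]1(C)CC(=O)C(=C(C)C)C[C@H]1C(C)=O | intermediate
15 | (4S,5R,10R)-4-hydroxyeudesm-7(11)-ene-3,8-dione (4α-OH, 4β-Me, trans-decalin) | O=C1CC[C@]2(C)CC(=O)C(=C(C)C)C[C@H]2[C@]1(C)O | intermediate
16 | (3S,4S,5R,10R)-3,4-dihydroxyeudesm-7(11)-en-8-one (3β,4α-diol) | O[C@H]1CC[C@]2(C)CC(=O)C(=C(C)C)C[C@H]2[C@]1(C)O | intermediate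
17 | (3S,4S,5R,10R)-11-hydroperoxy-3,4-dihydroxyeudesm-6-en-8-one | O[C@H]1CC[C@]2(C)CC(=O)C(C(C)(C)OO)=C[C@H]2[C@]1(C)O | intermediate
18 | (3S,4S,5R,10R)-3,4,11-trihydroxyeudesm-6-en-8-one | O[C@H]1CC[C@]2(C)CC(=O)C(C(C)(C)O)=C[C@H]2[C@]1(C)O | intermediate
19 | (R)-2-methylbutanoic acid | CC[C@@H](C)C(=O)O | starting material
20 | (3S,4S,5R,10R)-4,11-dihydroxy-8-oxoeudesm-6-en-3-yl (2R)-2-methylbutanoate, CNP0201989.1 | CC[C@@H](C)C(=O)O[C@H]1CC[C@]2(C)CC(=O)C(C(C)(C)O)=C[C@H]2[C@]1(C)O | target

**Step count and risks**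

Total step count: 8. Longest linear sequence: 8 steps (1 → 20); 2, 8 and 19 are bought.

The three steps most likely to fail are steps 5, 2 and 7.

Step 5 carries the most risk. The wanted C4 epimer has its methyl axial, syn to the C10 methyl, so it is the kinetically reasoned product and not the thermodynamic one, and C5 of 14 is epimerisable. The fallback sets out from 12 and comes back at 15. Ring-closing metathesis of 12 with second-generation Grubbs catalyst, (H2IMes)(PCy3)Cl2Ru=CHPh, in CH2Cl2 at 40 °C joins the vinyl and isopropenyl groups (the tetrasubstituted enone alkene is inert) and gives (5R,10R)-eudesma-3,7(11)-dien-8-one F1. OsO4 (cat.) with NMO adds to the 3,4-alkene from the α face, opposite the axial C10 methyl, and gives the cis-diol (3R,4S,5R,10R)-3,4-dihydroxyeudesm-7(11)-en-8-one F2. Dess–Martin periodinane oxidises its secondary 3α-hydroxyl and gives 15.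

Step 2 may suffer from addition of HI to the terminal alkene or from elimination toward the ring. The fallback sets out from 4 and comes back at 7. Acetolytic cyclobutane cleavage with BF3·OEt2, Zn(OAc)2 and Ac2O gives (4R,5R)-4-(2-acetoxypropan-2-yl)-5-(but-3-en-1-yl)-5-methylcyclohex-1-en-1-yl acetate F3. K2CO3 in MeOH removes both acetyl groups and gives (3R,4R)-3-(but-3-en-1-yl)-4-(2-hydroxypropan-2-yl)-3-methylcyclohexan-1-one F4. Burgess reagent dehydrates the tertiary alcohol by syn elimination toward a methyl group and gives 7.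

Step 7 may give hydrogen abstraction from the isopropylidene methyls, or the enone may react slowly with singlet oxygen. The fallback sets out from 7 and comes back at 18; it builds the hydroxyisopropyl enone before ring A and uses no singlet oxygen.
- IBX (DMSO, 70 °C) dehydrogenates 7 on the only side that bears β-hydrogens and gives (4S,5R)-5-(but-3-en-1-yl)-5-methyl-4-(prop-1-en-2-yl)cyclohex-2-en-1-one F5.
- LiSePh adds 1,4 and the lithium enolate is trapped by acetone to give the β-phenylselanyl aldol adduct F6 (not isolated). H2O2 with pyridine then effects selenoxide syn elimination to (4S,5R)-5-(but-3-en-1-yl)-2-(2-hydroxypropan-2-yl)-5-methyl-4-(prop-1-en-2-yl)cyclohex-2-en-1-one F7.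
- OsO4/NMO and then NaIO4 convert F7 through the pentaol F8 into 3-[(1R,2R)-2-acetyl-4-(2-hydroxypropan-2-yl)-1-methyl-5-oxocyclohex-3-en-1-yl]propanal F9.
- The triazolium-catalysed benzoin of step 5 closes ring A and gives (4S,5R,10R)-4,11-dihydroxyeudesm-6-ene-3,8-dione F10.
- NaBH4 in MeOH–CH2Cl2 at −78 °C reduces the saturated α-hydroxy ketone from the axial direction in preference to the hindered cross-conjugated enone and gives 18.

Further compounds
F1 | step 5 | (5R,10R)-eudesma-3,7(11)-dien-8-one | CC1=CCC[C@]2(C)CC(=O)C(=C(C)C)C[C@@H]12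
F2 | step 5 | (3R,4S,5R,10R)-3,4-dihydroxyeudesm-7(11)-en-8-one | O[C@@H]1CC[C@]2(C)CC(=O)C(=C(C)C)C[C@H]2[C@]1(C)O
F3 | step 2 | (4R,5R)-4-(2-acetoxypropan-2-yl)-5-(but-3-en-1-yl)-5-methylcyclohex-1-en-1-yl acetate | C=CCC[C@]1(C)CC(OC(C)=O)=CC[C@H]1C(C)(C)OC(C)=O
F4 | step 2 | (3R,4R)-3-(but-3-en-1-yl)-4-(2-hydroxypropan-2-yl)-3-methylcyclohexan-1-one | C=CCC[C@]1(C)CC(=O)CC[C@H]1C(C)(C)O
F5 | step 7 | (4S,5R)-5-(but-3-en-1-yl)-5-methyl-4-(prop-1-en-2-yl)cyclohex-2-en-1-one | C=CCC[C@]1(C)CC(=O)C=C[C@H]1C(C)=C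
F6 | step 7 | β-phenylselanyl aldol adduct of F5 with acetone (mixture at the two new ring carbons) | C=CCC[C@]1(C)CC(=O)C(C(C)(C)O)C([Se]c2ccccc2)[C@H]1C(C)=C
F7 | step 7 | (4S,5R)-5-(but-3-en-1-yl)-2-(2-hydroxypropan-2-yl)-5-methyl-4-(prop-1-en-2-yl)cyclohex-2-en-1-one | C=CCC[C@]1(C)CC(=O)C(C(C)(C)O)=C[C@H]1C(C)=C
F8 | step 7 | pentaol from dihydroxylation of both terminal alkenes of F7 (mixture at the two new carbinol carbons) | OCC(O)CC[C@]1(C)CC(=O)C(C(C)(C)O)=C[C@H]1C(C)(O)CO
F9 | step 7 | 3-[(1R,2R)-2-acetyl-4-(2-hydroxypropan-2-yl)-1-methyl-5-oxocyclohex-3-en-1-yl]propanal | O=CCC[C@]1(C)CC(=O)C(C(C)(C)O)=C[C@H]1C(C)=O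
F10 | step 7 | (4S,5R,10R)-4,11-dihydroxyeudesm-6-ene-3,8-dione | O=C1CC[C@]2(C)CC(=O)C(C(C)(C)O)=C[C@H]2[C@]1(C)O
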